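**Retrosynthetic overview** (locants are those of the octahydronaphthalene in the target name: ring A = C4a, C5–C8, C8a; ring B = C1–C4, C4a, C8a)

1. The dienoate C4–C5 bond is cut to an (E)-alkenylalane and methyl (2R,3E)-4-iodo-2-methylbut-3-enoate (stereocentre bought with the (S)-Roche ester); the alkenylalane comes from a terminal alkyne by Zr-catalysed carboalumination, which fixes the 5E double bond.
2. The alkyne comes from a 3-hydroxypropyl octalin, and that from a cross-conjugated dienone by face-selective hydrogenation (ring-fusion H trans to the angular methyl, relayed from C8a) and mixed-hydride removal of the carbonyl.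
3. Key disconnection: ring B is annulated onto bought ring A (2,2,6-trimethylcyclohexanone) in one acid-catalysed operation that forms the C1–C8a bond (Michael addition to the central carbon of an allenyl methyl ketone) and the C4–C4a bond (aldol condensation); a chiral phosphoric acid sets the quaternary C8a.
4. Enabling feature: in ring A, C4a lies between the gem-dimethyl carbon C5 and C8a, so the ring-A ketone can enolise only toward C8a and its carbonyl carbon can only be an aldol acceptor; in ring B, the tetrasubstituted C1=C2 bond with the C2 methyl and the first side-chain carbon on C1 is the image of the three allene carbons.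
5. Order of rings: ring A is bought; ring B is formed in step 2.

Key step: step 2

Assumption: 3-(triphenylphosphoranylidene)butan-2-one is taken as a purchasable stabilised ylide (otherwise one step from 3-bromobutan-2-one and PPh3).
Assumption: the (R) antipode of the phosphoric acid is taken to give the (R)-dienone; the sense of induction has to be fixed in a first run, and the (S) acid is used with nothing else changed if it is opposite.

**Route**

Step 1
Reactants: 1 4-(benzyloxy)butanoic acid; 2 3-(triphenylphosphoranylidene)butan-2-one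
Product: 5 7-(benzyloxy)-3-methylhepta-3,4-dien-2-one, via acid chloride 3 (not isolated), via ketene 4 (not isolated)
Conditions: (COCl)2, DMF (cat.), CH2Cl2, 0 °C → rt; evaporate; then 2, Et3N, CH2Cl2, 0 °C → rt
Reagents that add atoms: none
Why: Wittig olefination of a ketene made in situ from the acid chloride (allene synthesis with a stabilised ylide) should give the 1,2-allenyl ketone, whose axial chirality is irrelevant because it is lost in step 2.

Step 2
Reactants: 6 2,2,6-trimethylcyclohexanone; 5 7-(benzyloxy)-3-methylhepta-3,4-dien-2-one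
Product: 9 (R)-4-[3-(benzyloxy)propyl]-3,4a,8,8-tetramethyl-5,6,7,8-tetrahydronaphthalen-2(4aH)-one, via enedione 7 (not isolated), via aldol 8 (not isolated)
Conditions: (R)-TRIP [(R)-3,3'-bis(2,4,6-triisopropylphenyl)-1,1'-binaphthyl-2,2'-diyl hydrogen phosphate] (10 mol %), 6 (2 equiv), PhMe, 40 °C; then 110 °C, Dean–Stark, same flask
Reagents that add atoms: none
Why: Proposed new method: the phosphoric acid should enolise 6 toward its only α-CH carbon and, hydrogen-bonded to the enol OH and to the carbonyl of 5, deliver that tetrasubstituted enol carbon to the central allene carbon (Michael addition), after which the dienol tautomerises to the (Z)-enedione 7 and the same acid drives aldol addition of the methyl-ketone enol to the ring-A carbonyl (8) and loss of water to 9. The closest known reaction types are chiral-phosphoric-acid "enol catalysis" Michael additions of α-branched cyclic ketones to enones and to allenamides and the acid-catalysed Robinson annulation; what is new is their union with an allenyl ketone on a ketone this hindered. Ring B closes by a 6-(enolendo)-exo-trig aldol addition, and the dehydration can only place the double bond between C4 and C4a (target locants) because the other two neighbours of the carbinol carbon are quaternary. The one new stereocentre, the quaternary C8a, is set under catalyst control in the Michael step by face selection of the enol inside the chiral hydrogen-bonded ion pair. The step needs C- over O-attack and attack at the central allene carbon (secured by the soft enol and the conjugate position) and a single aldol mode (secured because the ring-A carbonyl has no α-hydrogen left and the only other enolisable site of 7 would close a four-membered ring).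

Step 3
Reactants: 9 (R)-4-[3-(benzyloxy)propyl]-3,4a,8,8-tetramethyl-5,6,7,8-tetrahydronaphthalen-2(4aH)-one
Product: 11 (4aS,8aS)-4-(3-hydroxypropyl)-3,4a,8,8-tetramethyl-4a,5,6,7,8,8a-hexahydronaphthalen-2(1H)-one, via benzyl ether 10 (not isolated)
Conditions: H2 (1 atm), Pd/C (10 wt %), EtOH, rt
Reagents that add atoms: none
Why: Heterogeneous catalytic hydrogenation should add hydrogen to the trisubstituted enone double bond from the face opposite the two syn-axial methyl groups (angular methyl and axial gem-methyl), which sets the ring-fusion hydrogen trans to the angular methyl by substrate control, leaves the tetrasubstituted enone alone and then cleaves the benzyl ether by hydrogenolysis.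

Step 4
Reactants: 11 (4aS,8aS)-4-(3-hydroxypropyl)-3,4a,8,8-tetramethyl-4a,5,6,7,8,8a-hexahydronaphthalen-2(1H)-one
Product: 12 3-[(4aS,8aS)-2,5,5,8a-tetramethyl-3,4,4a,5,6,7,8,8a-octahydronaphthalen-1-yl]propan-1-ol
Conditions: LiAlH4, AlCl3 (1:3), Et2O, 0 °C → reflux
Reagents that add atoms: none
Why: Mixed-hydride (chloroalane) deoxygenation of an α,β-unsaturated ketone: the allylic aluminium alkoxide ionises and hydride should go to the less hindered secondary terminus, so the CH2 forms and the tetrasubstituted double bond stays in place; no stereocentre is touched.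

Step 5
Reactants: 12 3-[(4aS,8aS)-2,5,5,8a-tetramethyl-3,4,4a,5,6,7,8,8a-octahydronaphthalen-1-yl]propan-1-ol
Product: 13 3-[(4aS,8aS)-2,5,5,8a-tetramethyl-3,4,4a,5,6,7,8,8a-octahydronaphthalen-1-yl]propanal
Conditions: Dess–Martin periodinane, CH2Cl2, 0 °C → rt
Reagents that add atoms: none
Why: Dess–Martin oxidation of the primary alcohol to the aldehyde under neutral conditions that leave the tetrasubstituted alkene alone.

Step 6
Reactants: 13 3-[(4aS,8aS)-2,5,5,8a-tetramethyl-3,4,4a,5,6,7,8,8a-octahydronaphthalen-1-yl]propanal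
Product: 14 4-[(4aS,8aS)-2,5,5,8a-tetramethyl-3,4,4a,5,6,7,8,8a-octahydronaphthalen-1-yl]but-1-yne
Conditions: dimethyl (1-diazo-2-oxopropyl)phosphonate, K2CO3, MeOH, 0 °C → rt
Reagents that add atoms: dimethyl (1-diazo-2-oxopropyl)phosphonate, COP(=O)(OC)C(=[N+]=[N-])C(C)=O
Why: Seyferth–Gilbert homologation in the Ohira–Bestmann variant should convert the aldehyde into the terminal alkyne under mild base; the aldehyde has no α-stereocentre to lose.

Step 7
Reactants: 15 methyl (S)-3-hydroxy-2-methylpropanoate ((S)-Roche ester)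
Product: 16 methyl (S)-3-[(tert-butyldimethylsilyl)oxy]-2-methylpropanoate
Conditions: t-BuMe2SiCl, imidazole, CH2Cl2, rt
Reagents that add atoms: tert-butyldimethylsilyl chloride, CC(C)(C)[Si](C)(C)Cl
Why: Silylation of the primary alcohol; the bought α-stereocentre is untouched.

Step 8
Reactants: 16 methyl (S)-3-[(tert-butyldimethylsilyl)oxy]-2-methylpropanoate
Product: 17 (S)-3-[(tert-butyldimethylsilyl)oxy]-2-methylpropanal
Conditions: i-Bu2AlH, CH2Cl2, −78 °C; Rochelle salt work-up; used crude
Reagents that add atoms: none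
Why: Partial reduction of the ester with i-Bu2AlH stops at the tetrahedral aluminium hemiacetal at low temperature and should give the aldehyde, which is used at once so that its α-stereocentre is kept.

Step 9
Reactants: 17 (S)-3-[(tert-butyldimethylsilyl)oxy]-2-methylpropanal
Product: 18 tert-butyl{[(2R,3E)-4-iodo-2-methylbut-3-en-1-yl]oxy}dimethylsilane
Conditions: CrCl2, CHI3, THF, 0 °C → rt
Reagents that add atoms: iodoform, IC(I)I
Why: Takai olefination should give the (E)-vinyl iodide under non-basic conditions that do not epimerise the α-stereocentre (the descriptor changes from S to R only through the priority rules).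

Step 10
Reactants: 18 tert-butyl{[(2R,3E)-4-iodo-2-methylbut-3-en-1-yl]oxy}dimethylsilane
Product: 19 (2R,3E)-4-iodo-2-methylbut-3-en-1-ol
Conditions: camphorsulfonic acid (cat.), MeOH, 0 °C → rt
Reagents that add atoms: none
Why: Acid-catalysed methanolysis of the primary silyl ether, which leaves the vinyl iodide and the stereocentre alone.

Step 11
Reactants: 19 (2R,3E)-4-iodo-2-methylbut-3-en-1-ol
Product: 21 (2R,3E)-4-iodo-2-methylbut-3-enoic acid, via aldehyde 20 (not isolated)
Conditions: TEMPO (cat.), PhI(OAc)2, MeCN/H2O, rt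
Reagents that add atoms: water, O
Why: TEMPO-catalysed oxidation with PhI(OAc)2 takes the alcohol through the aldehyde hydrate to the acid under near-neutral conditions, chosen so that the allylic α-stereocentre is not epimerised.

Step 12
Reactants: 21 (2R,3E)-4-iodo-2-methylbut-3-enoic acid
Product: 22 methyl (2R,3E)-4-iodo-2-methylbut-3-enoate
Conditions: Me3SiCHN2, MeOH/PhMe, 0 °C
Reagents that add atoms: trimethylsilyldiazomethane, C[Si](C)(C)C=[N+]=[N-]
Why: Esterification with trimethylsilyldiazomethane needs no base and should keep both the α-stereocentre and the β,γ-position of the double bond.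

Step 13
Reactants: 14 4-[(4aS,8aS)-2,5,5,8a-tetramethyl-3,4,4a,5,6,7,8,8a-octahydronaphthalen-1-yl]but-1-yne; 22 methyl (2R,3E)-4-iodo-2-methylbut-3-enoate
Product: 24 methyl (2R,3E,5E)-2,6-dimethyl-8-[(4aS,8aS)-2,5,5,8a-tetramethyl-3,4,4a,5,6,7,8,8a-octahydronaphthalen-1-yl]octa-3,5-dienoate, via alkenylalane 23 (not isolated)
Conditions: Me3Al, Cp2ZrCl2 (cat.), CH2Cl2, rt; volatiles removed in vacuo; then 22, Pd(PPh3)4 (cat.), ZnCl2 (cat.), THF, rt
Reagents that add atoms: trimethylaluminium, C[Al](C)C
Why: Zr-catalysed syn-carboalumination of the terminal alkyne (Negishi carboalumination) fixes the (E)-trisubstituted double bond, and Pd-catalysed cross-coupling of the alkenylalane with the (E)-iodide goes with retention at both sp2 carbons to the (3E,5E)-diene; the three stereocentres are carried through unchanged.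

**Compound list**

1 | 4-(benzyloxy)butanoic acid | OC(=O)CCCOCc1ccccc1 | starting material
2 | 3-(triphenylphosphoranylidene)butan-2-one | CC(=O)C(C)=P(c1ccccc1)(c1ccccc1)c1ccccc1 | starting material
3 | 4-(benzyloxy)butanoyl chloride | ClC(=O)CCCOCc1ccccc1 | intermediate
4 | 4-(benzyloxy)but-1-en-1-one (the ketene) | O=C=CCCOCc1ccccc1 | intermediate
5 | 7-(benzyloxy)-3-methylhepta-3,4-dien-2-one (racemic allene) | CC(=O)C(C)=C=CCCOCc1ccccc1 | intermediate
6 | 2,2,6-trimethylcyclohexanone (racemic) | CC1CCCC(C)(C)C1=O | starting material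
7 | (Z)-7-(benzyloxy)-3-methyl-4-[(R)-1,3,3-trimethyl-2-oxocyclohexyl]hept-3-en-2-one | CC(=O)/C(C)=C(/CCCOCc1ccccc1)[C@@]1(C)CCCC(C)(C)C1=O | intermediate
8 | (4aR)-4-[3-(benzyloxy)propyl]-8a-hydroxy-3,4a,8,8-tetramethyl-4a,5,6,7,8,8a-hexahydronaphthalen-2(1H)-one (either C8a epimer; both dehydrate) | O=C1CC2(O)C(C)(C)CCC[C@]2(C)C(CCCOCc2ccccc2)=C1C | intermediate
9 | (R)-4-[3-(benzyloxy)propyl]-3,4a,8,8-tetramethyl-5,6,7,8-tetrahydronaphthalen-2(4aH)-one | O=C1C=C2C(C)(C)CCC[C@]2(C)C(CCCOCc2ccccc2)=C1C | intermediate
10 | (4aS,8aS)-4-[3-(benzyloxy)propyl]-3,4a,8,8-tetramethyl-4a,5,6,7,8,8a-hexahydronaphthalen-2(1H)-one | O=C1C[C@H]2C(C)(C)CCC[C@]2(C)C(CCCOCc2ccccc2)=C1C | intermediate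
11 | (4aS,8aS)-4-(3-hydroxypropyl)-3,4a,8,8-tetramethyl-4a,5,6,7,8,8a-hexahydronaphthalen-2(1H)-one | O=C1C[C@H]2C(C)(C)CCC[C@]2(C)C(CCCO)=C1C | intermediate
12 | 3-[(4aS,8aS)-2,5,5,8a-tetramethyl-3,4,4a,5,6,7,8,8a-octahydronaphthalen-1-yl]propan-1-ol | OCCCC1=C(C)CC[C@H]2C(C)(C)CCC[C@]12C | intermediate
13 | 3-[(4aS,8aS)-2,5,5,8a-tetramethyl-3,4,4a,5,6,7,8,8a-octahydronaphthalen-1-yl]propanal | O=CCCC1=C(C)CC[C@H]2C(C)(C)CCC[C@]12C | intermediate
14 | 4-[(4aS,8aS)-2,5,5,8a-tetramethyl-3,4,4a,5,6,7,8,8a-octahydronaphthalen-1-yl]but-1-yne | C#CCCC1=C(C)CC[C@H]2C(C)(C)CCC[C@]12C | intermediate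
15 | methyl (S)-3-hydroxy-2-methylpropanoate ((S)-Roche ester) | COC(=O)[C@@H](C)CO | starting material
16 | methyl (S)-3-[(tert-butyldimethylsilyl)oxy]-2-methylpropanoate | COC(=O)[C@@H](C)CO[Si](C)(C)C(C)(C)C | intermediate
17 | (S)-3-[(tert-butyldimethylsilyl)oxy]-2-methylpropanal | O=C[C@@H](C)CO[Si](C)(C)C(C)(C)C | intermediate
18 | tert-butyl{[(2R,3E)-4-iodo-2-methylbut-3-en-1-yl]oxy}dimethylsilane | I/C=C/[C@@H](C)CO[Si](C)(C)C(C)(C)C | intermediate
19 | (2R,3E)-4-iodo-2-methylbut-3-en-1-ol | I/C=C/[C@@H](C)CO | intermediate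
20 | (2R,3E)-4-iodo-2-methylbut-3-enal | I/C=C/[C@@H](C)C=O | intermediate
21 | (2R,3E)-4-iodo-2-methylbut-3-enoic acid | I/C=C/[C@@H](C)C(=O)O | intermediate
22 | methyl (2R,3E)-4-iodo-2-methylbut-3-enoate | COC(=O)[C@H](C)/C=C/I | intermediate
23 | dimethyl{(1E)-2-methyl-4-[(4aS,8aS)-2,5,5,8a-tetramethyl-3,4,4a,5,6,7,8,8a-octahydronaphthalen-1-yl]but-1-en-1-yl}alumane | C[Al](C)/C=C(\C)CCC1=C(C)CC[C@H]2C(C)(C)CCC[C@]12C | intermediate
24 | methyl (2R,3E,5E)-2,6-dimethyl-8-[(4aS,8aS)-2,5,5,8a-tetramethyl-3,4,4a,5,6,7,8,8a-octahydronaphthalen-1-yl]octa-3,5-dienoate (CNP0152124.1) | COC(=O)[C@H](C)/C=C/C=C(\C)CCC1=C(C)CC[C@H]2C(C)(C)CCC[C@]12C | target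

**Step count and risks**

Total step count: 13. Longest linear sequence: 7 steps (steps 1–6 and 13; the branch of steps 7–13 is equally long).

Steps most likely to fail:

1. Step 2 (Proposed new method). Enolisation of the doubly hindered ketone may be too slow for the Michael addition to keep pace with acid-induced isomerisation of the allenone to a 2,4-dienone or its cycloisomerisation to a furan. Reversible Michael addition before ring closure may also erode the enantiomeric purity. The fallback uses known chemistry, stepwise and with resolution in place of asymmetric catalysis; it sets out from 6 and 5 and comes back at 9. Ketone 6 is converted with LiN(i-Pr)2 and Me3SiCl into its silyl enol ether trimethyl[(2,6,6-trimethylcyclohex-1-en-1-yl)oxy]silane F1. A Mukaiyama–Michael addition of F1 to 5 (TiCl4, CH2Cl2, −78 °C) should give after aqueous work-up the racemic enedione 7-(benzyloxy)-3-methyl-4-(1,3,3-trimethyl-2-oxocyclohexyl)hept-3-en-2-one F2. KOH in refluxing xylene with removal of water should close it by aldol condensation to the racemic dienone 4-[3-(benzyloxy)propyl]-3,4a,8,8-tetramethyl-5,6,7,8-tetrahydronaphthalen-2(4aH)-one F3. Preparative chromatography on a chiral stationary phase then delivers the (R) enantiomer 9.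

2. Step 13. The ester α-carbon may lose configuration through enolisation by Lewis-acidic aluminium and zinc species, the double bond may drift into conjugation, and residual Me3Al may transfer methyl to the ester. The fallback builds the ester after the coupling; it sets out from 14 and 18 and comes back at 24. Alkyne 14 is carboaluminated as in step 13 to 23, which is coupled under the same Pd catalysis with the silyl ether 18 to give tert-butyl{[(2R,3E,5E)-2,6-dimethyl-8-[(4aS,8aS)-2,5,5,8a-tetramethyl-3,4,4a,5,6,7,8,8a-octahydronaphthalen-1-yl]octa-3,5-dien-1-yl]oxy}dimethylsilane F5. Bu4NF in THF frees (2R,3E,5E)-2,6-dimethyl-8-[(4aS,8aS)-2,5,5,8a-tetramethyl-3,4,4a,5,6,7,8,8a-octahydronaphthalen-1-yl]octa-3,5-dien-1-ol F6. Dess–Martin oxidation gives the corresponding (2R,3E,5E)-octa-3,5-dienal F7, and Pinnick oxidation (NaClO2, NaH2PO4, 2-methylbut-2-ene, t-BuOH/H2O) gives the (2R,3E,5E)-octa-3,5-dienoic acid F8. Me3SiCHN2 in MeOH/PhMe then gives 24.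

3. Step 4. The allylic aluminium alkoxide may ionise and lose a proton to a ring diene, or take up hydride with allylic transposition, instead of clean replacement of oxygen by hydrogen. The fallback uses desulfurisation in place of ionising reduction; it sets out from 11 and comes back at 12. Enone 11 with ethane-1,2-dithiol and BF3·OEt2 in CH2Cl2 should give the ethylene dithioketal of 11 (spiro-1,3-dithiolane at the ring-B carbonyl carbon) F4, and Raney nickel in ethanol should replace both C–S bonds by C–H to give 12.

Further compounds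
F1 | step 2 | trimethyl[(2,6,6-trimethylcyclohex-1-en-1-yl)oxy]silane | CC1=C(O[Si](C)(C)C)C(C)(C)CCC1
F2 | step 2 | racemic (Z)-7-(benzyloxy)-3-methyl-4-(1,3,3-trimethyl-2-oxocyclohexyl)hept-3-en-2-one | CC(=O)/C(C)=C(/CCCOCc1ccccc1)C1(C)CCCC(C)(C)C1=O
F3 | step 2 | racemic 4-[3-(benzyloxy)propyl]-3,4a,8,8-tetramethyl-5,6,7,8-tetrahydronaphthalen-2(4aH)-one | O=C1C=C2C(C)(C)CCCC2(C)C(CCCOCc2ccccc2)=C1C
F4 | step 4 | ethylene dithioketal of 11 (spiro-1,3-dithiolane at the ring-B carbonyl carbon) | OCCCC1=C(C)C3(SCCS3)C[C@H]2C(C)(C)CCC[C@]12C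
F5 | step 13 | tert-butyl{[(2R,3E,5E)-2,6-dimethyl-8-[(4aS,8aS)-2,5,5,8a-tetramethyl-3,4,4a,5,6,7,8,8a-octahydronaphthalen-1-yl]octa-3,5-dien-1-yl]oxy}dimethylsilane | CC(C)(C)[Si](C)(C)OC[C@H](C)/C=C/C=C(\C)CCC1=C(C)CC[C@H]2C(C)(C)CCC[C@]12C
F6 | step 13 | (2R,3E,5E)-2,6-dimethyl-8-[(4aS,8aS)-2,5,5,8a-tetramethyl-3,4,4a,5,6,7,8,8a-octahydronaphthalen-1-yl]octa-3,5-dien-1-ol | OC[C@H](C)/C=C/C=C(\C)CCC1=C(C)CC[C@H]2C(C)(C)CCC[C@]12C
F7 | step 13 | (2R,3E,5E)-2,6-dimethyl-8-[(4aS,8aS)-2,5,5,8a-tetramethyl-3,4,4a,5,6,7,8,8a-octahydronaphthalen-1-yl]octa-3,5-dienal | O=C[C@H](C)/C=C/C=C(\C)CCC1=C(C)CC[C@H]2C(C)(C)CCC[C@]12C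
F8 | step 13 | (2R,3E,5E)-2,6-dimethyl-8-[(4aS,8aS)-2,5,5,8a-tetramethyl-3,4,4a,5,6,7,8,8a-octahydronaphthalen-1-yl]octa-3,5-dienoic acid | OC(=O)[C@H](C)/C=C/C=C(\C)CCC1=C(C)CC[C@H]2C(C)(C)CCC[C@]12C
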